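What would be left of the substrate at 55 min was my first question about the south-west flask, which has the charge of the south-east run.

| setting | south-east | east | west | south-west |
|---|---|---|---|---|
| substrate | 0.100 M | 0.0600 M | 0.300 M | 0.100 M |
| coupling partner | 0.110 M | 0.0700 M | 0.110 M | 0.110 M |
| catalyst | 0.00300 M | 0.00300 M | 0.00300 M | 0.00300 M |
| time |  |  |  | 55 min |

- south-east run (time / min: [target] / M): 4.4: 0.0082; 8.8: 0.0152; 13: 0.0227; 18: 0.0377; 22: 0.0445
- east run (time / min: [target] / M): 4.4: 0.0030; 8.8: 0.0059; 13: 0.0075; 18: 0.0124; 22: 0.0107
- west run (time / min: [target] / M): 4.4: 0.0267; 8.8: 0.0637; 13: 0.0960; 18: 0.1012; 22: 0.1043

(readings scatter by 0.002 M)

- Overall: substrate + coupling partner -> target, with catalyst as catalyst.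
- Constant volume, constant temperature.
- What is held in complexes is read along with the free species.
- An order is taken over about fifteen percent of the charge, up and down.

1. order of the initial rate in [substrate], near the charge of the south-east run, the rate being that where two percent of its substrate are target (one fixed amount of target, the same in the runs compared)
2. order of the initial rate in [coupling partner], near the charge of the south-east run, the rate being that where two percent of its substrate are target
3. the east run starts with 0.0400 M less of substrate and of coupling partner than the south-east run, and with no target. Compared where both hold the same amount of substrate, once fifteen percent of what the east run was charged with has turned into target, is the east run faster, slower or alike (within a tenth)?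
4. target in the south-west run at 55 min, as a share of the substrate charged

The south-east curve looked straight, so I used the rule of thumb of the bench and replaced it by one mean slope: mean reading over mean time, 0.00194 M min⁻¹. I then checked the error. At 22 min the line gave 0.0427 M against a reading of 0.0445 M, a gap smaller than the scatter of 0.002 M.

The useful quantity is the clearing time, the substrate charged divided by the mean slope: 51.6 min for the south-east run. It marks the border of the rule. In the south-west flask substrate is the limiting reagent, at 0.100 M against 0.110 M of coupling partner, and the asked time over the south-east clearing time is 1.07. The line therefore promised 0.107 M of target from 0.100 M of substrate, which cannot be, so it had to bend before 55 min.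

For the tail I started from the last south-east reading, which leaves 0.0555 M of substrate. I let the rate fall in step with that leftover, beginning at the mean slope. This gave a decay time of 28.6 min, and 0.0175 M of substrate left at 55 min. My figure for the south-west flask was thus 82.5% as target.

The forecast, with its ground “target accelerates the reaction”, put the share lower than mine, at 80% (range 68% to 92%), with orders of 1 in substrate and 0.85 in coupling partner, and the east run slower.

The south-west run gave 80.7%, which is 1.8 percentage points below my figure; the orders came out at 0.99 in substrate and 1.0 in coupling partner, and the east run was slower.

    catalyst + substrate ⇌ catalyst-substrate complex, settled at all times (5.810 L mol⁻¹)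
    catalyst-substrate complex + coupling partner → target + catalyst + by-product (61.80 L mol⁻¹ min⁻¹)
    2 catalyst ⇌ resting dimer, settled at all times (10400 L mol⁻¹)
    substrate + coupling partner + target → 2 target (9.480 L² mol⁻² min⁻¹)

The south-east run had turned half of its substrate into target at 24.7 min, which is half of its clearing time. The east run has a mean slope of 5.97 × 10⁻⁴ M min⁻¹, so its clearing time is 101 min, and half of that is 50.5 min. The east run reached that same conversion at 49.4 min.

The earlier runs and the new flask are calculated on assumed constants, noise included.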